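**Plan**

1. Numbering: chain C1 (CO2H) to C12; ring C1'–C6' (C1' carries the chain, C2' the methyl, C6' the gem-dimethyl group). The retrosynthesis cuts C7–C8 (cross-metathesis of two vinyl groups, then diimide), the dioxane bonds O–C3 and O–C6, the epoxide, and the ring bond C3'–C4'.
2. One aldehyde from geraniol, (4E)-6-silyloxy-4-methylhex-4-enal 5, is used twice: as C8–C12 plus C1' of fragment A and as C3–C8 of fragment B.
3. Fragment A: reverse prenylation brings C6', C5' and C4'; an enol triflate/Suzuki sequence brings C2', C3' and the ring methyl; the carbocycle is closed last at C3'–C4'. This works because C3' is the allylic CH2 of the tetrasubstituted C1'=C2' bond and C6' is quaternary: a C4' radical can add 6-endo to the CH2 end of a C3'=C2'–C1'=C12 diene, and H-transfer to C12 leaves the double bond at C1'=C2'. Both diene geometries converge.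
4. Sharpless epoxidation of the resulting allylic alcohol sets C9 and C10 without touching the ring alkene; oxidation and methylenation give the vinyl epoxide.
5. Fragment B: Brown anti-crotylboration sets C2 and C3; Sharpless epoxidation with the other tartrate, then invertive perhydrolysis at the tertiary epoxide carbon, sets C6–OO; invertive 6-exo displacement of the C3 mesylate closes the 1,2-dioxane; the two side arms are then trimmed to CO2Me and vinyl.
6. The fragments are joined by cross-metathesis, the new alkene is reduced with diimide, and the ester is saponified.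

Key step: step 10

Remark: geraniol (1), prenyl bromide (6), boronate 13 and the reagents in the Conditions lines are taken as commercial. Compounds 9–15 are drawn as the expected major geometric isomer at the enol triflate/diene; any minor isomer is carried along because step 10 erases that geometry.

**Route**

Step 1
Reactants: 1 geraniol
Product: 2 tert-butyl{[(2E)-3,7-dimethylocta-2,6-dien-1-yl]oxy}diphenylsilane
Conditions: t-BuPh2SiCl, imidazole, CH2Cl2, 0 °C → rt
Reagents that add atoms: tert-butyl(chloro)diphenylsilane, CC(C)(C)[Si](Cl)(c1ccccc1)c1ccccc1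
Why: Silylation of the primary allylic alcohol should give a robust ether whose bulk also shields the 2,3-alkene in step 2.

Step 2
Reactants: 2 geranyl silyl ether
Product: 3 tert-butyl{[(2E)-5-(3,3-dimethyloxiran-2-yl)-3-methylpent-2-en-1-yl]oxy}diphenylsilane (racemic)
Conditions: mCPBA (1 equiv), CH2Cl2, −20 → 0 °C
Reagents that add atoms: 3-chloroperoxybenzoic acid, OOC(=O)c1cccc(Cl)c1
Why: Prilezhaev epoxidation should favour the more electron-rich, unhindered 6,7-alkene over the 2,3-alkene deactivated by the allylic silyloxy group; the new stereocenter is racemic and is destroyed in step 3.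

Step 3
Reactants: 3 terminal epoxide
Product: 5 (4E)-6-[(tert-butyldiphenylsilyl)oxy]-4-methylhex-4-enal, via vicinal diol 4 (not isolated)
Conditions: H5IO6, THF/H2O, 0 °C → rt
Reagents that add atoms: none
Why: Periodic acid should hydrate the epoxide to diol 4 and cleave it at once (Malaprade glycol cleavage), leaving the trisubstituted allylic ether alkene untouched.

Step 4
Reactants: 5 aldehyde; 6 prenyl bromide (1-bromo-3-methylbut-2-ene)
Product: 7 (7E)-9-[(tert-butyldiphenylsilyl)oxy]-3,3,7-trimethylnona-1,7-dien-4-ol (racemic)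
Conditions: Zn dust, THF/sat. aq. NH4Cl, rt
Reagents that add atoms: none
Why: Barbier allylation, in which the prenylzinc species should add through its γ-carbon in a six-membered transition state, installs the quaternary gem-dimethyl carbon (C6') and a vinyl group (C5', C4') in one step; the carbinol center is oxidized away in step 5.

Step 5
Reactants: 7 homoallylic alcohol
Product: 8 (7E)-9-[(tert-butyldiphenylsilyl)oxy]-3,3,7-trimethylnona-1,7-dien-4-one
Conditions: Dess–Martin periodinane, NaHCO3, CH2Cl2, rt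
Reagents that add atoms: none
Why: Dess–Martin oxidation of the hindered secondary alcohol should give the β,γ-unsaturated ketone, which cannot move into conjugation because its α-carbon is quaternary.

Step 6
Reactants: 8 ketone
Product: 10 (4Z,7E)-9-[(tert-butyldiphenylsilyl)oxy]-3,3,7-trimethylnona-1,4,7-trien-4-yl trifluoromethanesulfonate, via potassium enolate 9 (not isolated)
Conditions: KN(SiMe3)2, THF, −78 °C; then PhNTf2, −78 → 0 °C
Reagents that add atoms: N-phenylbis(trifluoromethanesulfonimide), O=S(=O)(N(c1ccccc1)S(=O)(=O)C(F)(F)F)C(F)(F)F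
Why: The ketone has a single enolizable α-position, so kinetic deprotonation and O-triflation of enolate 9 should give one regioisomer of the enol triflate, mainly Z because the chain avoids the tertiary alkyl group.

Step 7
Reactants: 10 trienyl triflate
Product: 12 (4Z,7E)-9-[(tert-butyldiphenylsilyl)oxy]-1-hydroxy-3,3,7-trimethylnona-4,7-dien-4-yl trifluoromethanesulfonate, via B-alkyl-9-BBN borane 11 (not isolated)
Conditions: 9-BBN, THF, 0 °C → rt; then H2O2, aq. NaOAc, 0 °C → rt
Reagents that add atoms: hydrogen peroxide, OO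
Why: Brown hydroboration–oxidation, in which 9-BBN should add anti-Markovnikov only to the monosubstituted vinyl group and ignore the trisubstituted alkene and the electron-poor enol triflate, while the buffered oxidation of borane 11 spares the triflate.

Step 8
Reactants: 12 hydroxy enol triflate; 13 isopropenylboronic acid pinacol ester
Product: 14 (4E,7E)-9-[(tert-butyldiphenylsilyl)oxy]-3,3,7-trimethyl-4-(prop-1-en-2-yl)nona-4,7-dien-1-ol
Conditions: Pd(PPh3)4 (cat.), K2CO3, dioxane/H2O, 80 °C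
Reagents that add atoms: none
Why: Suzuki–Miyaura coupling of an alkenyl triflate with an alkenylboronate should proceed with retention and give the 2,3-disubstituted 1,3-diene without affecting the free alcohol or the silyl ether.

Step 9
Reactants: 14 diene alcohol
Product: 15 tert-butyl{[(2E,5E)-9-iodo-3,7,7-trimethyl-6-(prop-1-en-2-yl)nona-2,5-dien-1-yl]oxy}diphenylsilane
Conditions: I2, PPh3, imidazole, CH2Cl2, 0 °C, dark
Reagents that add atoms: iodine, II
Why: Appel-type iodination should convert the unhindered primary alcohol into the iodide under neutral conditions that the diene tolerates.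

Step 10
Reactants: 15 diene iodide
Product: 16 tert-butyl{[(2E)-3-methyl-5-(2,6,6-trimethylcyclohex-1-en-1-yl)pent-2-en-1-yl]oxy}diphenylsilane
Conditions: Bu3SnH (syringe pump), AIBN (cat.), PhH, 80 °C, high dilution
Reagents that add atoms: none
Why: Bu3Sn• abstracts iodine to give the primary radical at C4', which adds to the CH2 terminus (C3') of the isopropenyl unit, and the resulting allyl radical (C2'–C1'–C12) takes a hydrogen atom from Bu3SnH at its exocyclic end C12, leaving the tetrasubstituted C1'=C2' bond in the ring. The closest known reaction type is the tin hydride cyclization of 5-substituted hex-5-enyl radicals and of alkyl radicals onto 1,3-dienes. The ring closes in the 6-endo-trig mode; no stereocenter is formed, and both geometric isomers of the diene pass through the same allyl radical, so the step is stereoconvergent. It needs 6-endo over 5-exo selectivity, which the fully substituted internal diene carbon C2' should secure, because 5-exo attack would hit that hindered carbon and give a non-stabilized primary radical whereas 6-endo attack gives an allyl radical. It also needs hydrogen transfer to C12 and not to C2', which the tertiary, ring-flanked C2' terminus and the allylic strain between the C2' methyl and the side chain should secure. Slow addition of the stannane keeps reduction before cyclization and hydrostannation of the diene low, and the remote trisubstituted alkene is too far away to take part.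

Step 11
Reactants: 16 cyclized silyl ether
Product: 17 (2E)-3-methyl-5-(2,6,6-trimethylcyclohex-1-en-1-yl)pent-2-en-1-ol
Conditions: Bu4NF, THF, 0 °C → rt
Reagents that add atoms: none
Why: Fluoride-mediated desilylation should free the primary allylic alcohol without touching either alkene.

Step 12
Reactants: 17 allylic alcohol
Product: 18 [(2S,3S)-3-methyl-3-[2-(2,6,6-trimethylcyclohex-1-en-1-yl)ethyl]oxiran-2-yl]methanol
Conditions: Ti(OiPr)4 (cat.), L-(+)-diethyl tartrate, t-BuOOH, 4 Å MS, CH2Cl2, −20 °C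
Reagents that add atoms: tert-butyl hydroperoxide, CC(C)(C)OO
Why: Sharpless asymmetric epoxidation acts only on the allylic alcohol alkene, so the tetrasubstituted ring alkene survives, and the L-(+)-tartrate should deliver oxygen to the face that gives the (2S,3S)-epoxy alcohol (C9 and C10 of the target), as it does with geraniol.

Step 13
Reactants: 18 epoxy alcohol
Product: 19 (2R,3S)-3-methyl-3-[2-(2,6,6-trimethylcyclohex-1-en-1-yl)ethyl]oxirane-2-carbaldehyde
Conditions: Dess–Martin periodinane, NaHCO3, CH2Cl2, 0 °C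
Reagents that add atoms: none
Why: Buffered Dess–Martin oxidation should give the epoxy aldehyde without epimerization or epoxide opening; the descriptor at the epoxide CH changes only because the priorities change.

Step 14
Reactants: 19 epoxy aldehyde
Product: 20 (2S,3S)-3-ethenyl-2-methyl-2-[2-(2,6,6-trimethylcyclohex-1-en-1-yl)ethyl]oxirane (fragment A)
Conditions: Ph3PCH3Br, KN(SiMe3)2, THF, 0 °C; then 19, −78 → 0 °C
Reagents that add atoms: methyltriphenylphosphonium bromide, C[P+](c1ccccc1)(c1ccccc1)c1ccccc1.[Br-]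
Why: Wittig methylenation with a preformed non-stabilized ylide at low temperature should give the vinyl epoxide without epimerizing the epoxide CH.

Step 15
Reactants: 5 aldehyde
Product: 22 (3S,4R,7E)-9-[(tert-butyldiphenylsilyl)oxy]-3,7-dimethylnona-1,7-dien-4-ol, via diisopinocampheylborinate 21 (not isolated)
Conditions: trans-but-2-ene, n-BuLi, KOtBu, THF, −78 → −45 °C; (−)-Ipc2BOMe; BF3·OEt2, −78 °C; then 5; NaOH, H2O2, rt
Reagents that add atoms: (E)-crotyldiisopinocampheylborane, C/C=C/CB([C@@H]1C[C@@H]2C[C@H]([C@H]1C)C2(C)C)[C@@H]1C[C@@H]2C[C@H]([C@H]1C)C2(C)C, made in the flask from trans-but-2-ene, C/C=C/C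
Why: Brown crotylboration, in which the (E)-crotylborane reacts through a chair-like Zimmerman–Traxler transition state to give the anti adduct and the isopinocampheyl groups derived from (+)-α-pinene are expected to direct attack to the Si face of the aldehyde, sets C2 and the C3 carbinol (R here, inverted in step 20).

Step 16
Reactants: 22 anti homoallylic alcohol
Product: 23 (3S,4R,7E)-9-[(tert-butyldiphenylsilyl)oxy]-3,7-dimethylnona-1,7-dien-4-yl methanesulfonate
Conditions: MsCl, Et3N, CH2Cl2, 0 °C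
Reagents that add atoms: methanesulfonyl chloride, CS(=O)(=O)Cl
Why: Sulfonylation of the secondary alcohol with retention provides the leaving group for the later invertive ring closure.

Step 17
Reactants: 23 silyl ether mesylate
Product: 24 (3S,4R,7E)-9-hydroxy-3,7-dimethylnona-1,7-dien-4-yl methanesulfonate
Conditions: HF·pyridine, pyridine, THF, 0 °C → rt
Reagents that add atoms: none
Why: Buffered HF·pyridine desilylation should free the allylic alcohol without displacing or eliminating the secondary mesylate.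

Step 18
Reactants: 24 allylic alcohol
Product: 25 (3S,4R)-6-[(2R,3R)-3-(hydroxymethyl)-2-methyloxiran-2-yl]-3-methylhex-1-en-4-yl methanesulfonate
Conditions: Ti(OiPr)4 (cat.), D-(−)-diethyl tartrate, t-BuOOH, 4 Å MS, CH2Cl2, −20 °C
Reagents that add atoms: tert-butyl hydroperoxide, CC(C)(C)OO
Why: Sharpless asymmetric epoxidation with the D-(−)-tartrate should give the (2R,3R)-epoxy alcohol under reagent control, while the isolated vinyl group and the mesylate do not react.

Step 19
Reactants: 25 epoxy alcohol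
Product: 26 (3S,4R,7S,8R)-7-hydroperoxy-8,9-dihydroxy-3,7-dimethylnon-1-en-4-yl methanesulfonate
Conditions: H2O2 (anhydrous, in Et2O), H3PMo12O40 (cat.), Et2O, rt
Reagents that add atoms: hydrogen peroxide, OO
Why: Acid-catalysed perhydrolysis of the epoxide, in which hydrogen peroxide should attack the tertiary carbon (more cationic character, remote from the deactivating CH2OH) with inversion, sets the C6 peroxide stereocenter.

Step 20
Reactants: 26 hydroperoxy mesylate
Product: 27 (1R)-1-[(3S,6S)-6-[(2S)-but-3-en-2-yl]-3-methyl-1,2-dioxan-3-yl]ethane-1,2-diol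
Conditions: Cs2CO3, DMF, 0 °C → rt
Reagents that add atoms: none
Why: The mild base deprotonates only the hydroperoxide, which should displace the secondary mesylate in a 6-exo-tet SN2 reaction with inversion, closing the 1,2-dioxane and setting C3.

Step 21
Reactants: 27 dioxane diol
Product: 29 (2R)-2-[(3S,6S)-6-[(1R)-1,2-dihydroxyethyl]-6-methyl-1,2-dioxan-3-yl]propanoic acid, via β-peroxy aldehyde 28 (not isolated)
Conditions: O3, MeCN/H2O, 0 °C; then NaClO2, NaH2PO4, rt
Reagents that add atoms: ozone, [O-][O+]=O; sodium chlorite, [Na+].[O-]Cl=O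
Why: Ozonolysis in wet acetonitrile should give aldehyde 28 directly and chlorite oxidation (Pinnick type) in the same flask should convert it to the acid before the β-peroxy aldehyde can epimerize or eliminate, while the dialkyl peroxide and the diol are inert to both reagents.

Step 22
Reactants: 29 acid
Product: 30 methyl (2R)-2-[(3S,6S)-6-[(1R)-1,2-dihydroxyethyl]-6-methyl-1,2-dioxan-3-yl]propanoate
Conditions: Me3SiCHN2, MeOH/toluene, 0 °C
Reagents that add atoms: (trimethylsilyl)diazomethane, C[Si](C)(C)C=[N+]=[N-]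
Why: Esterification with (trimethylsilyl)diazomethane in methanol is mild enough to spare the peroxide and the diol.

Step 23
Reactants: 30 diol ester
Product: 31 methyl (2R)-2-[(3S,6S)-6-formyl-6-methyl-1,2-dioxan-3-yl]propanoate
Conditions: NaIO4, THF/pH 7 buffer, 0 °C → rt
Reagents that add atoms: none
Why: Malaprade glycol cleavage should give the α-peroxy aldehyde, which has no α-hydrogen and so cannot epimerize.

Step 24
Reactants: 31 aldehyde
Product: 32 methyl (2R)-2-[(3S,6S)-6-ethenyl-6-methyl-1,2-dioxan-3-yl]propanoate (fragment B)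
Conditions: Ph3PCH3Br, KN(SiMe3)2, THF, 0 °C; then 31, −78 → 0 °C
Reagents that add atoms: methyltriphenylphosphonium bromide, C[P+](c1ccccc1)(c1ccccc1)c1ccccc1.[Br-]
Why: Wittig methylenation of the aldehyde at low temperature should be faster than attack of the ylide on the ester or on the O–O bond.

Step 25
Reactants: 20 vinyl epoxide (excess); 32 vinyl dioxane
Product: 33 methyl (2R)-2-[(3S,6S)-6-methyl-6-[(E)-2-[(2S,3S)-3-methyl-3-[2-(2,6,6-trimethylcyclohex-1-en-1-yl)ethyl]oxiran-2-yl]ethenyl]-1,2-dioxan-3-yl]propanoate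
Conditions: second-generation Hoveyda–Grubbs catalyst RuCl2(H2IMes)(=CH-C6H4-2-OiPr) (cat.), CH2Cl2, 40 °C
Reagents that add atoms: none
Why: Olefin cross-metathesis should join the two vinyl groups because neither partner homodimerizes readily, the ruthenium carbene tolerates the dialkyl peroxide, epoxide and ester, and the tetrasubstituted ring alkene is inert.

Step 26
Reactants: 33 alkene
Product: 34 methyl (2R)-2-[(3S,6R)-6-methyl-6-{2-[(2S,3S)-3-methyl-3-[2-(2,6,6-trimethylcyclohex-1-en-1-yl)ethyl]oxiran-2-yl]ethyl}-1,2-dioxan-3-yl]propanoate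
Conditions: 2-nitrobenzenesulfonohydrazide, Et3N, CH2Cl2, rt
Reagents that add atoms: none
Why: Diimide made in the flask transfers H2 in a concerted syn fashion to the disubstituted alkene and should not touch the O–O bond, the epoxide or the tetrasubstituted ring alkene.

Step 27
Reactants: 34 methyl ester
Product: 35 (2R)-2-[(3S,6R)-6-methyl-6-{2-[(2S,3S)-3-methyl-3-[2-(2,6,6-trimethylcyclohex-1-en-1-yl)ethyl]oxiran-2-yl]ethyl}-1,2-dioxan-3-yl]propanoic acid (target)
Conditions: LiOH, THF/H2O, 0 °C → rt; then aq. H3PO4 to pH 4–5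
Reagents that add atoms: lithium hydroxide, [Li+].[OH-]
Why: Mild saponification followed by buffered acidification should leave the epoxide, the peroxide and the C2 stereocenter intact.

**Compound list**

1 | geraniol, (2E)-3,7-dimethylocta-2,6-dien-1-ol | CC(C)=CCC/C(C)=C/CO | starting material
2 | tert-butyl{[(2E)-3,7-dimethylocta-2,6-dien-1-yl]oxy}diphenylsilane | CC(C)=CCC/C(C)=C/CO[Si](c1ccccc1)(c1ccccc1)C(C)(C)C | intermediate
3 | tert-butyl{[(2E)-5-(3,3-dimethyloxiran-2-yl)-3-methylpent-2-en-1-yl]oxy}diphenylsilane (racemic) | CC1(C)OC1CC/C(C)=C/CO[Si](c1ccccc1)(c1ccccc1)C(C)(C)C | intermediate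
4 | (6E)-8-[(tert-butyldiphenylsilyl)oxy]-2,6-dimethyloct-6-ene-2,3-diol (racemic, not isolated) | CC(C)(O)C(O)CC/C(C)=C/CO[Si](c1ccccc1)(c1ccccc1)C(C)(C)C | intermediate
5 | (4E)-6-[(tert-butyldiphenylsilyl)oxy]-4-methylhex-4-enal | O=CCC/C(C)=C/CO[Si](c1ccccc1)(c1ccccc1)C(C)(C)C | intermediate
6 | prenyl bromide, 1-bromo-3-methylbut-2-ene | CC(C)=CCBr | starting material
7 | (7E)-9-[(tert-butyldiphenylsilyl)oxy]-3,3,7-trimethylnona-1,7-dien-4-ol (racemic) | C=CC(C)(C)C(O)CC/C(C)=C/CO[Si](c1ccccc1)(c1ccccc1)C(C)(C)C | intermediate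
8 | (7E)-9-[(tert-butyldiphenylsilyl)oxy]-3,3,7-trimethylnona-1,7-dien-4-one | C=CC(C)(C)C(=O)CC/C(C)=C/CO[Si](c1ccccc1)(c1ccccc1)C(C)(C)C | intermediate
9 | potassium (4Z,7E)-9-[(tert-butyldiphenylsilyl)oxy]-3,3,7-trimethylnona-1,4,7-trien-4-olate (not isolated) | C=CC(C)(C)/C([O-])=C/C/C(C)=C/CO[Si](c1ccccc1)(c1ccccc1)C(C)(C)C.[K+] | intermediate
10 | (4Z,7E)-9-[(tert-butyldiphenylsilyl)oxy]-3,3,7-trimethylnona-1,4,7-trien-4-yl trifluoromethanesulfonate | C=CC(C)(C)/C(OS(=O)(=O)C(F)(F)F)=C/C/C(C)=C/CO[Si](c1ccccc1)(c1ccccc1)C(C)(C)C | intermediate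
11 | (4Z,7E)-1-(9-borabicyclo[3.3.1]nonan-9-yl)-9-[(tert-butyldiphenylsilyl)oxy]-3,3,7-trimethylnona-4,7-dien-4-yl trifluoromethanesulfonate (not isolated) | B1(CCC(C)(C)/C(OS(=O)(=O)C(F)(F)F)=C/C/C(C)=C/CO[Si](c2ccccc2)(c2ccccc2)C(C)(C)C)C2CCCC1CCC2 | intermediate
12 | (4Z,7E)-9-[(tert-butyldiphenylsilyl)oxy]-1-hydroxy-3,3,7-trimethylnona-4,7-dien-4-yl trifluoromethanesulfonate | OCCC(C)(C)/C(OS(=O)(=O)C(F)(F)F)=C/C/C(C)=C/CO[Si](c1ccccc1)(c1ccccc1)C(C)(C)C | intermediate
13 | isopropenylboronic acid pinacol ester, 4,4,5,5-tetramethyl-2-(prop-1-en-2-yl)-1,3,2-dioxaborolane | CC(=C)B1OC(C)(C)C(C)(C)O1 | starting material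
14 | (4E,7E)-9-[(tert-butyldiphenylsilyl)oxy]-3,3,7-trimethyl-4-(prop-1-en-2-yl)nona-4,7-dien-1-ol | OCCC(C)(C)/C(C(C)=C)=C/C/C(C)=C/CO[Si](c1ccccc1)(c1ccccc1)C(C)(C)C | intermediate
15 | tert-butyl{[(2E,5E)-9-iodo-3,7,7-trimethyl-6-(prop-1-en-2-yl)nona-2,5-dien-1-yl]oxy}diphenylsilane | ICCC(C)(C)/C(C(C)=C)=C/C/C(C)=C/CO[Si](c1ccccc1)(c1ccccc1)C(C)(C)C | intermediate
16 | tert-butyl{[(2E)-3-methyl-5-(2,6,6-trimethylcyclohex-1-en-1-yl)pent-2-en-1-yl]oxy}diphenylsilane | CC1=C(CC/C(C)=C/CO[Si](c2ccccc2)(c2ccccc2)C(C)(C)C)C(C)(C)CCC1 | intermediate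
17 | (2E)-3-methyl-5-(2,6,6-trimethylcyclohex-1-en-1-yl)pent-2-en-1-ol | CC1=C(CC/C(C)=C/CO)C(C)(C)CCC1 | intermediate
18 | [(2S,3S)-3-methyl-3-[2-(2,6,6-trimethylcyclohex-1-en-1-yl)ethyl]oxiran-2-yl]methanol | CC1=C(CC[C@]2(C)O[C@H]2CO)C(C)(C)CCC1 | intermediate
19 | (2R,3S)-3-methyl-3-[2-(2,6,6-trimethylcyclohex-1-en-1-yl)ethyl]oxirane-2-carbaldehyde | CC1=C(CC[C@]2(C)O[C@H]2C=O)C(C)(C)CCC1 | intermediate
20 | (2S,3S)-3-ethenyl-2-methyl-2-[2-(2,6,6-trimethylcyclohex-1-en-1-yl)ethyl]oxirane | CC1=C(CC[C@]2(C)O[C@H]2C=C)C(C)(C)CCC1 | intermediate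
21 | (3S,4R,7E)-9-[(tert-butyldiphenylsilyl)oxy]-3,7-dimethylnona-1,7-dien-4-yl diisopinocampheylborinate (not isolated) | CC(C)(C)[Si](c1ccccc1)(c1ccccc1)OC/C=C(\C)CC[C@H]([C@@H](C)C=C)OB([C@@H]1C[C@@H]2C[C@H]([C@H]1C)C2(C)C)[C@@H]1C[C@@H]2C[C@H]([C@H]1C)C2(C)C | intermediate
22 | (3S,4R,7E)-9-[(tert-butyldiphenylsilyl)oxy]-3,7-dimethylnona-1,7-dien-4-ol | CC(C)(C)[Si](c1ccccc1)(c1ccccc1)OC/C=C(\C)CC[C@H]([C@@H](C)C=C)O | intermediate
23 | (3S,4R,7E)-9-[(tert-butyldiphenylsilyl)oxy]-3,7-dimethylnona-1,7-dien-4-yl methanesulfonate | CC(C)(C)[Si](c1ccccc1)(c1ccccc1)OC/C=C(\C)CC[C@H]([C@@H](C)C=C)OS(C)(=O)=O | intermediate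
24 | (3S,4R,7E)-9-hydroxy-3,7-dimethylnona-1,7-dien-4-yl methanesulfonate | OC/C=C(\C)CC[C@H]([C@@H](C)C=C)OS(C)(=O)=O | intermediate
25 | (3S,4R)-6-[(2R,3R)-3-(hydroxymethyl)-2-methyloxiran-2-yl]-3-methylhex-1-en-4-yl methanesulfonate | OC[C@H]1O[C@]1(C)CC[C@H]([C@@H](C)C=C)OS(C)(=O)=O | intermediate
26 | (3S,4R,7S,8R)-7-hydroperoxy-8,9-dihydroxy-3,7-dimethylnon-1-en-4-yl methanesulfonate | OC[C@@H](O)[C@@](C)(OO)CC[C@H]([C@@H](C)C=C)OS(C)(=O)=O | intermediate
27 | (1R)-1-[(3S,6S)-6-[(2S)-but-3-en-2-yl]-3-methyl-1,2-dioxan-3-yl]ethane-1,2-diol | OC[C@@H](O)[C@]1(C)CC[C@@H]([C@@H](C)C=C)OO1 | intermediate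
28 | (2R)-2-[(3S,6S)-6-[(1R)-1,2-dihydroxyethyl]-6-methyl-1,2-dioxan-3-yl]propanal (not isolated) | OC[C@@H](O)[C@]1(C)CC[C@@H]([C@@H](C)C=O)OO1 | intermediate
29 | (2R)-2-[(3S,6S)-6-[(1R)-1,2-dihydroxyethyl]-6-methyl-1,2-dioxan-3-yl]propanoic acid | OC[C@@H](O)[C@]1(C)CC[C@@H]([C@@H](C)C(=O)O)OO1 | intermediate
30 | methyl (2R)-2-[(3S,6S)-6-[(1R)-1,2-dihydroxyethyl]-6-methyl-1,2-dioxan-3-yl]propanoate | OC[C@@H](O)[C@]1(C)CC[C@@H]([C@@H](C)C(=O)OC)OO1 | intermediate
31 | methyl (2R)-2-[(3S,6S)-6-formyl-6-methyl-1,2-dioxan-3-yl]propanoate | O=C[C@]1(C)CC[C@@H]([C@@H](C)C(=O)OC)OO1 | intermediate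
32 | methyl (2R)-2-[(3S,6S)-6-ethenyl-6-methyl-1,2-dioxan-3-yl]propanoate | C=C[C@]1(C)CC[C@@H]([C@@H](C)C(=O)OC)OO1 | intermediate
33 | methyl (2R)-2-[(3S,6S)-6-methyl-6-[(E)-2-[(2S,3S)-3-methyl-3-[2-(2,6,6-trimethylcyclohex-1-en-1-yl)ethyl]oxiran-2-yl]ethenyl]-1,2-dioxan-3-yl]propanoate | CC1=C(CC[C@]2(C)O[C@H]2/C=C/[C@]2(C)CC[C@@H]([C@@H](C)C(=O)OC)OO2)C(C)(C)CCC1 | intermediate
34 | methyl (2R)-2-[(3S,6R)-6-methyl-6-{2-[(2S,3S)-3-methyl-3-[2-(2,6,6-trimethylcyclohex-1-en-1-yl)ethyl]oxiran-2-yl]ethyl}-1,2-dioxan-3-yl]propanoate | CC1=C(CC[C@]2(C)O[C@H]2CC[C@]2(C)CC[C@@H]([C@@H](C)C(=O)OC)OO2)C(C)(C)CCC1 | intermediate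
35 | (2R)-2-[(3S,6R)-6-methyl-6-{2-[(2S,3S)-3-methyl-3-[2-(2,6,6-trimethylcyclohex-1-en-1-yl)ethyl]oxiran-2-yl]ethyl}-1,2-dioxan-3-yl]propanoic acid | CC1=C(CC[C@]2(C)O[C@H]2CC[C@]2(C)CC[C@@H]([C@@H](C)C(=O)O)OO2)C(C)(C)CCC1 | target

**Step count and risks**

Total: 27 steps. Longest linear sequence: 17 steps (steps 1–14, then 25–27).

Most likely to fail:

1. Step 20. E2 loss of the β-branched secondary mesylate, or base-induced fragmentation of the β-hydroxy hydroperoxide, may outrun the 6-exo-tet displacement. The fallback sets out from aldehyde 5 and makes the C3–O bond by conjugate addition instead. Wittig olefination of 5 with methyl 2-(triphenylphosphoranylidene)propanoate should give methyl (2E,6E)-8-[(tert-butyldiphenylsilyl)oxy]-2,6-dimethylocta-2,6-dienoate F1. HF·pyridine should give methyl (2E,6E)-8-hydroxy-2,6-dimethylocta-2,6-dienoate F2. Sharpless epoxidation with D-(−)-diethyl tartrate should give methyl (2E)-5-[(2R,3R)-3-(hydroxymethyl)-2-methyloxiran-2-yl]-2-methylpent-2-enoate F3, and perhydrolysis as in step 19 should give methyl (2E,6S,7R)-6-hydroperoxy-7,8-dihydroxy-2,6-dimethyloct-2-enoate F4. Intramolecular oxa-Michael addition of the hydroperoxide (Et2NH, CF3CH2OH) then closes the dioxane and comes back to the route at 30. C6 is still fixed by the epoxide, but C3 and C2 arise under substrate control, so diastereomers would have to be separated.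

2. Step 25. Slow metathesis at the fully substituted allylic carbon may allow catalyst decay and Lewis-acid opening of the vinyl epoxide. The fallback sets out from 17 and 31 and joins the halves by a Wittig reaction. PBr3 should convert 17 into 2-[(3E)-5-bromo-3-methylpent-3-en-1-yl]-1,3,3-trimethylcyclohex-1-ene F5, and PPh3 should give [(2E)-3-methyl-5-(2,6,6-trimethylcyclohex-1-en-1-yl)pent-2-en-1-yl]triphenylphosphonium bromide F6. Its ylide (n-BuLi, THF, −78 °C) with aldehyde 31 should give methyl (2R)-2-[(3S,6S)-6-methyl-6-[(1Z,3E)-4-methyl-6-(2,6,6-trimethylcyclohex-1-en-1-yl)hexa-1,3-dien-1-yl]-1,2-dioxan-3-yl]propanoate F7. Diimide should reduce only the disubstituted alkene to give methyl (2R)-2-[(3S,6R)-6-methyl-6-[(3E)-4-methyl-6-(2,6,6-trimethylcyclohex-1-en-1-yl)hex-3-en-1-yl]-1,2-dioxan-3-yl]propanoate F8. Shi epoxidation (ketone derived from L-fructose, KHSO5, K2CO3) of the trisubstituted alkene then comes back at 34; it must favour the chain alkene over the hindered ring alkene, which is the weak point of this fallback.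

3. Step 10. 5-exo closure, hydrogen transfer to the ring end of the allyl radical, or reduction before cyclization may erode the yield. The fallback sets out from 12 and forms the same ring bond by enolate alkylation. Carbonylative Stille coupling (CO, Me4Sn, Pd(PPh3)4, LiCl) should give (3Z,6E)-8-[(tert-butyldiphenylsilyl)oxy]-3-(4-hydroxy-2-methylbutan-2-yl)-6-methylocta-3,6-dien-2-one F9, and Appel iodination should give (3Z,6E)-8-[(tert-butyldiphenylsilyl)oxy]-3-(4-iodo-2-methylbutan-2-yl)-6-methylocta-3,6-dien-2-one F10. LiN(iPr)2 at −78 °C should form the kinetic enolate at the acetyl methyl group, which closes the ring by 6-exo-tet alkylation to (2Z)-2-[(3E)-5-[(tert-butyldiphenylsilyl)oxy]-3-methylpent-3-en-1-ylidene]-3,3-dimethylcyclohexan-1-one F11. Conjugate reduction with K[(s-Bu)3BH] and trapping of the regiodefined enolate with PhNTf2 should give 2-[(3E)-5-[(tert-butyldiphenylsilyl)oxy]-3-methylpent-3-en-1-yl]-3,3-dimethylcyclohex-1-en-1-yl trifluoromethanesulfonate F12, and Me2CuLi then installs the ring methyl group and comes back at 16.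

**Further compounds**

F1 | step 20 | methyl (2E,6E)-8-[(tert-butyldiphenylsilyl)oxy]-2,6-dimethylocta-2,6-dienoate | COC(=O)/C(C)=C/CC/C(C)=C/CO[Si](c1ccccc1)(c1ccccc1)C(C)(C)C
F2 | step 20 | methyl (2E,6E)-8-hydroxy-2,6-dimethylocta-2,6-dienoate | COC(=O)/C(C)=C/CC/C(C)=C/CO
F3 | step 20 | methyl (2E)-5-[(2R,3R)-3-(hydroxymethyl)-2-methyloxiran-2-yl]-2-methylpent-2-enoate | COC(=O)/C(C)=C/CC[C@@]1(C)O[C@@H]1CO
F4 | step 20 | methyl (2E,6S,7R)-6-hydroperoxy-7,8-dihydroxy-2,6-dimethyloct-2-enoate | COC(=O)/C(C)=C/CC[C@](C)(OO)[C@H](O)CO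
F5 | step 25 | 2-[(3E)-5-bromo-3-methylpent-3-en-1-yl]-1,3,3-trimethylcyclohex-1-ene | CC1=C(CC/C(C)=C/CBr)C(C)(C)CCC1
F6 | step 25 | [(2E)-3-methyl-5-(2,6,6-trimethylcyclohex-1-en-1-yl)pent-2-en-1-yl]triphenylphosphonium bromide | CC1=C(CC/C(C)=C/C[P+](c2ccccc2)(c2ccccc2)c2ccccc2)C(C)(C)CCC1.[Br-]
F7 | step 25 | methyl (2R)-2-[(3S,6S)-6-methyl-6-[(1Z,3E)-4-methyl-6-(2,6,6-trimethylcyclohex-1-en-1-yl)hexa-1,3-dien-1-yl]-1,2-dioxan-3-yl]propanoate | CC1=C(CC/C(C)=C/C=C\[C@]2(C)CC[C@@H]([C@@H](C)C(=O)OC)OO2)C(C)(C)CCC1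
F8 | step 25 | methyl (2R)-2-[(3S,6R)-6-methyl-6-[(3E)-4-methyl-6-(2,6,6-trimethylcyclohex-1-en-1-yl)hex-3-en-1-yl]-1,2-dioxan-3-yl]propanoate | CC1=C(CC/C(C)=C/CC[C@]2(C)CC[C@@H]([C@@H](C)C(=O)OC)OO2)C(C)(C)CCC1
F9 | step 10 | (3Z,6E)-8-[(tert-butyldiphenylsilyl)oxy]-3-(4-hydroxy-2-methylbutan-2-yl)-6-methylocta-3,6-dien-2-one | CC(=O)/C(=C\C/C(C)=C/CO[Si](c1ccccc1)(c1ccccc1)C(C)(C)C)C(C)(C)CCO
F10 | step 10 | (3Z,6E)-8-[(tert-butyldiphenylsilyl)oxy]-3-(4-iodo-2-methylbutan-2-yl)-6-methylocta-3,6-dien-2-one | CC(=O)/C(=C\C/C(C)=C/CO[Si](c1ccccc1)(c1ccccc1)C(C)(C)C)C(C)(C)CCI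
F11 | step 10 | (2Z)-2-[(3E)-5-[(tert-butyldiphenylsilyl)oxy]-3-methylpent-3-en-1-ylidene]-3,3-dimethylcyclohexan-1-one | O=C1CCCC(C)(C)/C1=C/C/C(C)=C/CO[Si](c1ccccc1)(c1ccccc1)C(C)(C)C
F12 | step 10 | 2-[(3E)-5-[(tert-butyldiphenylsilyl)oxy]-3-methylpent-3-en-1-yl]-3,3-dimethylcyclohex-1-en-1-yl trifluoromethanesulfonate | CC(C)(C)[Si](c1ccccc1)(c1ccccc1)OC/C=C(\C)CCC1=C(OS(=O)(=O)C(F)(F)F)CCCC1(C)C
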